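Ring B with C17, the C9 oxygen, the C5 stereocentre and the gem-dimethyl carbon C4 is the p-menthane skeleton of (R)-carvone. The route rests on a [3+3] annulation that lays C1–C2–C3 across C10 and C4, which sit 1,3 across C5 in 6-methylcarvone as the enolisable α′ carbon and the isopropenyl carbon. In one flask the C10 enolate is allylated (SN2′) by 2,3-bis(phenylsulfonyl)propene, anti to the isopropenyl group, and iron-hydride hydrogen-atom transfer then turns that group into the C4 tertiary radical, which closes 6-endo onto the new vinyl sulfone. Ring A, the C10 quaternary centre and the gem-dimethyl carbon arise together; singlet oxygen later places both ring B oxygens on the α face.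

Key step: step 2

Remark on numbering and configuration: labdane numbering is used for all bicyclic compounds (ring A = C1–C5, C10; ring B = C5–C10). The target SMILES is read as the 5α-H, 10β-CH3, 8α-CH3, 9α-OH (side chain β), 6α-OAc isomer, (5S,6S,8R,9R,10S).
Remark on starting materials: compounds 1, 3 and 12 are taken as purchased.

Step 1
Reactants: 1 (R)-(−)-carvone
Product: 2 6-methylcarvone (epimers at the new centre)
Conditions: LiN(i-Pr)2, THF, −78 °C; MeI, −78 → 0 °C
Reagents that add atoms: iodomethane, CI
Why: Kinetic deprotonation at the α′ carbon of the enone and SN2 methylation of the lithium enolate (enolate alkylation) should give 2; the new centre is formed without control, which is harmless because it is planarised again in step 2.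

Step 2
Reactants: 2 6-methylcarvone; 3 2,3-bis(phenylsulfonyl)prop-1-ene
Product: 5 2ξ-(phenylsulfonyl)-11,12,13,14,15,16-hexanorlabd-7-en-9-one, via vinyl sulfone 4 (not isolated)
Conditions: LiN(i-Pr)2, THF, −78 → −30 °C; 3 (1.0 equiv), −78 → 0 °C; then EtOH, Fe(acac)3 (0.3 equiv), PhSiH3, 60 °C
Reagents that add atoms: none
Why: The fully substituted lithium enolate of 2 adds to the CH2 terminus of the vinyl sulfone in 3 and expels benzenesulfinate (SN2′ allylation), which makes the C1–C10 bond and leaves a 2-sulfonylallyl group; the iron hydride formed from Fe(acac)3 and PhSiH3 then transfers a hydrogen atom to the isopropenyl CH2, and the tertiary C4 radical adds to the terminal carbon C3 of the vinyl sulfone, after which the α-sulfonyl radical is reduced by divalent iron and protonated by EtOH. The closest known reaction types are the second α′-alkylation of 6-alkylcarvone enolates and the iron-hydride reductive olefin coupling (Giese-type addition) to vinyl sulfones. Ring A is closed in the 6-endo-trig radical mode, preferred over 5-exo because the nucleophilic radical attacks the unsubstituted electron-poor terminus and produces a sulfone-stabilised radical. C10 is set in the allylation, the electrophile entering anti to the C5 isopropenyl group so that C1 lies trans to C4 and the methyl cis; C5 comes unchanged from carvone, so the trans ring fusion is fixed before the ring closes, and C2 forms as an uncontrolled mixture that is erased in step 6. The step needs hydrogen-atom transfer to the electron-rich 1,1-disubstituted alkene instead of the enone or the vinyl sulfone, which the polarity preference of the metal hydride secures, and it needs cyclisation to outrun intermolecular addition, which the one-to-one stoichiometry of 3 and the six-membered transition state secure.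

Step 3
Reactants: 5 2ξ-(phenylsulfonyl)-11,12,13,14,15,16-hexanorlabd-7-en-9-one
Product: 6 2ξ-(phenylsulfonyl)-11,12,13,14,15,16-hexanorlabda-6,8-dien-9-yl trifluoromethanesulfonate
Conditions: KN(SiMe3)2, THF, −78 °C; PhNTf2, −78 → 0 °C
Reagents that add atoms: N-phenylbis(trifluoromethanesulfonimide), O=S(=O)(N(c1ccccc1)S(=O)(=O)C(F)(F)F)C(F)(F)F
Why: With no α′ hydrogen left, the amide base removes the γ hydrogen at C6 to give the linear dienolate, whose O-sulfonylation (enol triflate formation) should give the 6,8-dienyl triflate; no stereocentre is formed and the α-sulfonyl C–H is too weakly acidic to interfere.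

Step 4
Reactants: 6 2ξ-(phenylsulfonyl)-11,12,13,14,15,16-hexanorlabda-6,8-dien-9-yl trifluoromethanesulfonate
Product: 7 2ξ-(phenylsulfonyl)-13,14,15,16-tetranorlabda-6,8,11-triene
Conditions: vinyl-B(pin), PdCl2(dppf) (5 mol %), K3PO4, THF/H2O, 65 °C
Reagents that add atoms: 4,4,5,5-tetramethyl-2-vinyl-1,3,2-dioxaborolane, C=CB1OC(C)(C)C(C)(C)O1
Why: Suzuki–Miyaura coupling of the alkenyl triflate with the vinylboronate attaches C11–C12 to C9 as a vinyl group; no stereocentre is formed and the ring-locked E geometry of the central C8=C9 bond rules out electrocyclisation of the triene.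

Step 5
Reactants: 7 2ξ-(phenylsulfonyl)-13,14,15,16-tetranorlabda-6,8,11-triene
Product: 9 9α-hydroxy-2ξ-(phenylsulfonyl)-13,14,15,16-tetranorlabda-7,11-dien-6-one, via endoperoxide 8 (not isolated)
Conditions: O2, tetraphenylporphyrin (cat.), hν, CH2Cl2, −20 °C; then Et3N, 0 °C → rt
Reagents that add atoms: dioxygen, O=O
Why: Singlet oxygen should add [4+2] to the cisoid homoannular 6,8-diene in preference to the vinyl-containing s-trans diene and from the α face, anti to the axial C10 methyl and the 4β methyl, so that the C9–O bond is set α, and the Kornblum–DeLaMare rearrangement of the endoperoxide by loss of the only bridgehead hydrogen (H6) then gives the 6-ketone and the 9α tertiary alcohol.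

Step 6
Reactants: 9 9α-hydroxy-2ξ-(phenylsulfonyl)-13,14,15,16-tetranorlabda-7,11-dien-6-one
Product: 11 13,14,15,16-tetranorlabd-11-ene-6α,9α-diol, via hydroxy ketone 10 (not isolated)
Conditions: Li (12 equiv), NH3/THF, −78 °C; then EtOH, −78 → −33 °C; NH4Cl
Reagents that add atoms: none
Why: Birch-type dissolving-metal reduction should do three things in one pot: the enone is reduced with axial (β) protonation at C8, which leaves the methyl equatorial (8α), the resulting ketone is reduced to the thermodynamically preferred equatorial 6α alcohol once EtOH is added, and the C2–S bond is cleaved reductively, while the isolated vinyl group and the tertiary lithium alkoxide are not touched.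

Step 7
Reactants: 11 13,14,15,16-tetranorlabd-11-ene-6α,9α-diol; 12 3-bromofuran-2(5H)-one
Product: 14 6α,9α-dihydroxylabd-13-en-16,15-olide, via alkylborane 13 (not isolated)
Conditions: 9-BBN-H (3.5 equiv), THF, 0 °C → rt; then 12, PdCl2(dppf) (10 mol %), AsPh3, K3PO4 aq., DMF, rt
Reagents that add atoms: none
Why: Anti-Markovnikov hydroboration of the vinyl group puts boron on C12 and the B-alkyl Suzuki–Miyaura coupling with the α-bromobutenolide forms the C12–C13 bond; no stereocentre is formed, the excess borane covers the two hydroxyl groups and the mild phosphate base spares the lactone.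

Step 8
Reactants: 14 6α,9α-dihydroxylabd-13-en-16,15-olide
Product: 15 6α-acetoxy-9α-hydroxylabd-13-en-16,15-olide (CNP0205088.2)
Conditions: Ac2O, pyridine, DMAP (cat.), CH2Cl2, 0 °C → rt
Reagents that add atoms: acetic anhydride, CC(=O)OC(C)=O
Why: DMAP-catalysed acylation should acetylate the secondary equatorial 6α hydroxyl only, the tertiary 9α hydroxyl flanked by two fully substituted carbons being inert under these conditions.

Compound list
1 | (R)-(−)-carvone, (5R)-2-methyl-5-(prop-1-en-2-yl)cyclohex-2-en-1-one | CC1=CC[C@H](CC1=O)C(C)=C | starting material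
2 | 6-methylcarvone, (5R)-2,6-dimethyl-5-(prop-1-en-2-yl)cyclohex-2-en-1-one, both C6 epimers | CC1=CC[C@@H](C(C)=C)C(C)C1=O | intermediate
3 | 2,3-bis(phenylsulfonyl)prop-1-ene | C=C(CS(=O)(=O)c1ccccc1)S(=O)(=O)c1ccccc1 | starting material
4 | 6-methyl-6-[2-(phenylsulfonyl)prop-2-en-1-yl]carvone, sulfonylallyl group trans to the isopropenyl group | CC1=CC[C@@H](C(C)=C)[C@](C)(CC(=C)S(=O)(=O)c2ccccc2)C1=O | intermediate (not isolated)
5 | 2ξ-(phenylsulfonyl)-11,12,13,14,15,16-hexanorlabd-7-en-9-one, trans-fused (5α-H, 10β-CH3), C2 epimers | C1C=C(C)C(=O)[C@@]2(C)CC(S(=O)(=O)c3ccccc3)CC(C)(C)[C@H]12 | intermediate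
6 | 2ξ-(phenylsulfonyl)-11,12,13,14,15,16-hexanorlabda-6,8-dien-9-yl trifluoromethanesulfonate (5α-H, 10β-CH3) | C1=CC(C)=C(OS(=O)(=O)C(F)(F)F)[C@@]2(C)CC(S(=O)(=O)c3ccccc3)CC(C)(C)[C@H]12 | intermediate
7 | 2ξ-(phenylsulfonyl)-13,14,15,16-tetranorlabda-6,8,11-triene (5α-H, 10β-CH3) | C1=CC(C)=C(C=C)[C@@]2(C)CC(S(=O)(=O)c3ccccc3)CC(C)(C)[C@H]12 | intermediate
8 | 6α,9α-epidioxy-2ξ-(phenylsulfonyl)-13,14,15,16-tetranorlabda-7,11-diene | O1O[C@H]2C=C(C)[C@]1(C=C)[C@@]3(C)CC(S(=O)(=O)c4ccccc4)CC(C)(C)[C@H]23 | intermediate (not isolated)
9 | 9α-hydroxy-2ξ-(phenylsulfonyl)-13,14,15,16-tetranorlabda-7,11-dien-6-one (vinyl group 9β) | O=C1C=C(C)[C@](O)(C=C)[C@@]2(C)CC(S(=O)(=O)c3ccccc3)CC(C)(C)[C@H]12 | intermediate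
10 | 9α-hydroxy-13,14,15,16-tetranorlabd-11-en-6-one (8α-CH3) | O=C1C[C@@H](C)[C@](O)(C=C)[C@@]2(C)CCCC(C)(C)[C@H]12 | intermediate (not isolated)
11 | 13,14,15,16-tetranorlabd-11-ene-6α,9α-diol (8α-CH3) | O[C@H]1C[C@@H](C)[C@](O)(C=C)[C@@]2(C)CCCC(C)(C)[C@H]12 | intermediate
12 | 3-bromofuran-2(5H)-one | O=C1OCC=C1Br | starting material
13 | 12-(9-borabicyclo[3.3.1]nonan-9-yl)-13,14,15,16-tetranorlabdane-6α,9α-diol (hydroxyl groups drawn free; in the flask partly O-borylated) | O[C@H]1C[C@@H](C)[C@](O)(CCB3C4CCCC3CCC4)[C@@]2(C)CCCC(C)(C)[C@H]12 | intermediate (not isolated)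
14 | 6α,9α-dihydroxylabd-13-en-16,15-olide | O[C@H]1C[C@@H](C)[C@](O)(CCC2=CCOC2=O)[C@@]2(C)CCCC(C)(C)[C@H]12 | intermediate
15 | 6α-acetoxy-9α-hydroxylabd-13-en-16,15-olide (CNP0205088.2) | CC(=O)O[C@H]1C[C@@H](C)[C@](O)(CCC2=CCOC2=O)[C@@]2(C)CCCC(C)(C)[C@H]12 | target

Total step count: 8
Longest linear sequence: 8 steps (1 → 15)

Steps most likely to fail

Step 2. The telescoped radical stage may stall because lithium benzenesulfinate and diisopropylamine left from the enolate stage poison the iron hydride, or the C4 radical may be reduced before it cyclises. The fallback sets out from 4, isolated by aqueous work-up after the enolate stage, and generates the same radical from a halide instead of by hydrogen-atom transfer. HBr in AcOH/CH2Cl2 at 0 °C should add in the Markovnikov sense to the isopropenyl group only, giving the tertiary bromide F1. Bu3SnH with azobisisobutyronitrile in benzene at 80 °C under slow addition should then abstract bromine and close ring A by the tin-hydride Giese cyclisation. This comes back to the route at 5.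

Step 6. The three reductions may not all run cleanly in one pot: the C9 oxygen may be lost by γ-elimination from the enone radical anion, the sulfone may cleave on the aryl side, or the ketone may survive. The fallback sets out from 9 and separates the events. SmI2 in THF/MeOH at −78 °C should reduce only the enone C=C bond, with the same axial protonation at C8, to give the sulfonyl hydroxy ketone F2. Na(Hg) with Na2HPO4 in MeOH at −20 °C should then remove the sulfone. This comes back to the route at 10, which is now isolated and reduced to the equatorial alcohol 11 with SmI2, H2O and Et3N in THF.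

Step 7. Transmetalation of the alkylborane may be slowed by borinate formation at the neighbouring 9-hydroxyl, and the bromobutenolide may be degraded by aqueous base before it couples. The fallback sets out from 11 and replaces the boron coupling by a reductive cross-electrophile coupling. Hydroboration with 9-BBN-H followed by NaOH/H2O2 should give the triol F4. I2, PPh3 and imidazole in CH2Cl2 at 0 °C (Appel-type iodination) should convert only the primary hydroxyl, giving the iodide F5. NiCl2(dme), 4,4′-di-tert-butyl-2,2′-bipyridine and Zn in dimethylacetamide at rt should then join F5 to 12 under neutral conditions. This comes back to the route at 14.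

Further compounds
F1 | step 2 | (5R)-5-(2-bromopropan-2-yl)-2,6-dimethyl-6-[2-(phenylsulfonyl)prop-2-en-1-yl]cyclohex-2-en-1-one, hydrobromide of 4 | CC1=CC[C@@H](C(C)(C)Br)[C@](C)(CC(=C)S(=O)(=O)c2ccccc2)C1=O
F2 | step 6 | 9α-hydroxy-2ξ-(phenylsulfonyl)-13,14,15,16-tetranorlabd-11-en-6-one (8α-CH3) | O=C1C[C@@H](C)[C@](O)(C=C)[C@@]2(C)CC(S(=O)(=O)c3ccccc3)CC(C)(C)[C@H]12
F4 | step 7 | 13,14,15,16-tetranorlabdane-6α,9α,12-triol | O[C@H]1C[C@@H](C)[C@](O)(CCO)[C@@]2(C)CCCC(C)(C)[C@H]12
F5 | step 7 | 12-iodo-13,14,15,16-tetranorlabdane-6α,9α-diol | O[C@H]1C[C@@H](C)[C@](O)(CCI)[C@@]2(C)CCCC(C)(C)[C@H]12
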